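The closed, stirred, isothermal vessel is charged with free monomer and initiator, and the two flasks in question are one recipe read at two times.

| flask | free monomer | initiator | remark | time |
|---|---|---|---|---|
| north-west | 0.033 M | 33 µM | run made earlier |  |
| north | 0.033 M | 50 µM | run made earlier |  |
| south | 0.050 M | 66 µM | run made earlier |  |
| Sunday's | 0.033 M | 66 µM |  | 2.5 min |
| Tuesday's | 0.033 M | 66 µM |  | 10 min |

| run | time / min | monomer in chains / % | free monomer / % |
|---|---|---|---|
| north-west | 0.200 | 2 | 100 |
| north-west | 0.667 | 3 | 95 |
| north-west | 1.00 | 2 | 96 |
| north-west | 1.50 | 6 | 92 |
| north-west | 2.50 | 10 | 90 |
| north-west | 3.00 | 11 | 89 |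
| north | 0.200 | 0 | 101 |
| north | 0.667 | 3 | 96 |
| north | 1.00 | 7 | 94 |
| north | 1.50 | 9 | 89 |
| north | 2.50 | 12 | 87 |
| north | 3.00 | 15 | 83 |
| south | 0.250 | 5 | 98 |
| south | 0.833 | 10 | 93 |
| south | 1.33 | 13 | 87 |
| south | 2.00 | 21 | 81 |
| south | 3.00 | 26 | 74 |

(readings scatter by 1.5 percentage points)

- which of the two ends with the longer chains by the average number of monomer units in a chain (chains begun, living or dead) ("neither" if they lie within 10%) (Sunday's / Tuesday's / neither)
- average number of monomer units in a chain (chains begun, living or dead) at the end, Sunday's
- average number of monomer units in a chain (chains begun, living or dead) at the end, Tuesday's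

- the average divides the monomer in chains by the number of chains begun, living and dead together
- the earlier runs do not show the number of chains; that part of a forecast is a guess

Read as first-order losses from their last readings and scaled to 66 µM of initiator, the north-west and north runs average 0.0798 min⁻¹ at 0.033 M. The south run, with 0.050 M of free monomer and the same initiator, reads 0.100 min⁻¹, which is faster.

My reckoning takes this difference to mean that chains also shed monomer, so that net loss follows free monomer minus a constant floor, the equilibrium monomer concentration. The ratio of the two readings then gives the ceiling share, the fraction of the charge lying above that floor, 56.9% at 0.033 M. It carries the scatter of a few readings. Dividing it by the first-order reading at 0.033 M, taken as the starting rate, gives an approach time of 7.13 min.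

Two extreme versions bracket the curve. A very short reading follows the starting rate, and a very long one stands at the ceiling share. The reckoned share, the ceiling share times one minus exp(−t/approach time), lies below both. Sunday's 2.5 min is shorter than the approach time, so its share stays near the starting line, at 16.8% against 19.9%. Tuesday's 10 min is longer, so its share bends toward the ceiling, at 42.9%. Guessing one chain per initiator, each share is multiplied by 500, which gives 84.2 and 215.

The forecast, holding that “The rate scales with initiator to the first power”, names Tuesday's with 88 and 265, the second above my value.

The flask gives Tuesday's as the longer, with 85.9 for Sunday's and 202 for Tuesday's, the latter below the reckoned value.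

    free monomer + initiator → living end + monomer in chains (k = 9.40 L mol⁻¹ s⁻¹)
    free monomer + living end → monomer in chains + living end, rate k2*[living end]*[free monomer] (k = 44.0 L mol⁻¹ s⁻¹)
    monomer in chains + living end → free monomer + living end, rate k3*[living end] as long as [monomer in chains] is above zero (k = 0.740 s⁻¹)

The neighbouring flask is Sunday's recipe read at 1.5 min, which is shorter than the approach time. The ceiling share and approach time put 10.8% of the charge in chains there, a length of 54.0. That flask holds 11.1% in chains, and its average chain has 55.6 monomer units.

(The readings were computed with constants of no real substance; noise was put on by code.)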